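**Retrosynthetic overview**
- The target comes from its pentamethyl ether. Sodium ethanethiolate removes one methyl per ring, and the phenoxide formed first on the dimethoxy ring shields that ring's second OMe.
- The pentamethyl ether comes from a dithiane/benzhydrol precursor. One Raney nickel treatment turns C(SR)2 and CH(OH) into the two missing CH2 groups.
- Key disconnection is the bond between the central ring and the ethylene bridge. The masked acyl anion ArCH2C(=O)⁻ (a lithiated dithiane) adds to the electrophilic carbon of a 3-methoxyaryne, and p-anisaldehyde traps the resulting aryllithium in the same flask.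
- The dithiane comes from 1,3-dithiane and 3,5-dimethoxybenzyl bromide. The aryne precursor comes from 4-methoxybenzylzinc chloride and 4-bromo-3-fluoroanisole.
- No ring is formed. All four benzene rings are bought.

Assumption: the target has no stereocentre and is achiral, so no enantiomer has to be chosen. The one stereocentre made on the way (the carbinol in 14) is racemic and is removed in step 4.

**Step 1**
Reactants: 1 4-methoxybenzyl chloride; 2 4-bromo-3-fluoroanisole
Product: 4 2-fluoro-4-methoxy-1-(4-methoxybenzyl)benzene, via (4-methoxybenzyl)zinc chloride 3 (not isolated)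
Conditions: 1, Zn dust, LiCl, THF, 25 °C; then 2, Pd(OAc)2 (1 mol %), SPhos (2 mol %), THF, 25–50 °C
Reagents that add atoms: none
Why: This is a Negishi sp3–sp2 cross-coupling in which the benzylic zinc reagent couples at C–Br only, leaving C–F and OMe untouched, so F ends up ortho to the benzyl group and meta to OMe without ambiguity.

**Step 2**
Reactants: 5 1,3-dithiane; 6 3,5-dimethoxybenzyl bromide
Product: 8 2-(3,5-dimethoxybenzyl)-1,3-dithiane, via 2-lithio-1,3-dithiane 7 (not isolated)
Conditions: 5, n-BuLi, THF, −30 °C, 1.5 h; then 6, −78 °C → rt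
Reagents that add atoms: none
Why: This is a Corey–Seebach alkylation in which the formyl anion equivalent displaces a reactive benzylic bromide by SN2, and no stereocentre is formed.

**Step 3 (key step)**
Reactants: 4 2-fluoro-4-methoxy-1-(4-methoxybenzyl)benzene; 8 2-(3,5-dimethoxybenzyl)-1,3-dithiane; 9 4-methoxybenzaldehyde
Product: 14 (±)-{2-[2-(3,5-dimethoxybenzyl)-1,3-dithian-2-yl]-6-methoxy-3-(4-methoxybenzyl)phenyl}(4-methoxyphenyl)methanol, via 2-lithio-2-(3,5-dimethoxybenzyl)-1,3-dithiane 10 (not isolated), via [2-fluoro-6-methoxy-3-(4-methoxybenzyl)phenyl]lithium 11 (not isolated), via 3-methoxy-6-(4-methoxybenzyl)benzyne 12 (not isolated), via {2-[2-(3,5-dimethoxybenzyl)-1,3-dithian-2-yl]-6-methoxy-3-(4-methoxybenzyl)phenyl}lithium 13 (not isolated)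
Conditions: 8 (1.6 equiv), n-BuLi, THF, −25 °C, 2 h; separately 4, n-BuLi, THF, −78 °C, 1 h; cannulate 10 into 11, −78 → −10 °C, 2 h; recool to −78 °C, 9, → 0 °C; H2O
Reagents that add atoms: none
Why: Proposed new method: lithiation of 4 between F and OMe followed by loss of LiF gives the 3-alkoxyaryne 12, whose carbon meta to OMe is the more electrophilic terminus (inductive and distortion control), so the masked acyl anion 10, whose carbon is an electrophilic C=O carbon when unmasked, bonds to that electrophilic aryne carbon; because 10 is fully substituted, adduct 13 has no acidic C–H next to the new OMe-stabilised aryllithium, which therefore survives until 9 captures it; the closest known reaction type is the three-component aryne coupling (carbometalation of a 3-alkoxybenzyne generated from a lithiated fluoroanisole, then an aldehyde trap) combined with Corey–Seebach dithiane chemistry; the carbinol carbon forms racemic and is erased in step 4.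

**Step 4**
Reactants: 14 (±)-{2-[2-(3,5-dimethoxybenzyl)-1,3-dithian-2-yl]-6-methoxy-3-(4-methoxybenzyl)phenyl}(4-methoxyphenyl)methanol
Product: 15 2-[2-(3,5-dimethoxyphenyl)ethyl]-4-methoxy-1,3-bis(4-methoxybenzyl)benzene
Conditions: Raney Ni (W-2, large excess), H2 (balloon), EtOH, reflux
Reagents that add atoms: none
Why: Mozingo-type Raney nickel desulfurization converts the dithiane carbon to CH2, the same reagent hydrogenolyses the doubly aryl-activated benzhydrol C–OH, aryl methyl ethers survive, and the only stereocentre disappears.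

**Step 5**
Reactants: 15 2-[2-(3,5-dimethoxyphenyl)ethyl]-4-methoxy-1,3-bis(4-methoxybenzyl)benzene
Product: 16 3-[2-(3-hydroxy-5-methoxyphenyl)ethyl]-2,4-bis(4-hydroxybenzyl)phenol (target)
Conditions: NaSEt (12 equiv), DMF, 150 °C, argon; then 1 M HCl
Reagents that add atoms: none
Why: This is a thiolate SN2 O-demethylation in which each ring loses one methyl, and on the dimethoxy ring the first phenoxide makes the second cleavage (which would expel a dianion) far slower, so exactly one OMe remains there.

**Compound list**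
1 | 4-methoxybenzyl chloride | COc1ccc(CCl)cc1 | starting material
2 | 4-bromo-3-fluoroanisole | COc1ccc(Br)c(F)c1 | starting material
3 | (4-methoxybenzyl)zinc chloride | COc1ccc(C[Zn]Cl)cc1 | intermediate (not isolated)
4 | 2-fluoro-4-methoxy-1-(4-methoxybenzyl)benzene | COc1ccc(Cc2ccc(OC)cc2F)cc1 | intermediate
5 | 1,3-dithiane | C1CSCSC1 | starting material
6 | 3,5-dimethoxybenzyl bromide | COc1cc(CBr)cc(OC)c1 | starting material
7 | 2-lithio-1,3-dithiane | [Li]C1SCCCS1 | intermediate (not isolated)
8 | 2-(3,5-dimethoxybenzyl)-1,3-dithiane | COc1cc(CC2SCCCS2)cc(OC)c1 | intermediate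
9 | 4-methoxybenzaldehyde | COc1ccc(C=O)cc1 | starting material
10 | 2-lithio-2-(3,5-dimethoxybenzyl)-1,3-dithiane | COc1cc(CC2([Li])SCCCS2)cc(OC)c1 | intermediate (not isolated)
11 | [2-fluoro-6-methoxy-3-(4-methoxybenzyl)phenyl]lithium | COc1ccc(Cc2ccc(OC)c([Li])c2F)cc1 | intermediate (not isolated)
12 | 3-methoxy-6-(4-methoxybenzyl)benzyne | COC1=CC=C(Cc2ccc(OC)cc2)C#C1 | intermediate (not isolated)
13 | {2-[2-(3,5-dimethoxybenzyl)-1,3-dithian-2-yl]-6-methoxy-3-(4-methoxybenzyl)phenyl}lithium | COc1ccc(Cc2ccc(OC)c([Li])c2C2(Cc3cc(OC)cc(OC)c3)SCCCS2)cc1 | intermediate (not isolated)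
14 | (±)-{2-[2-(3,5-dimethoxybenzyl)-1,3-dithian-2-yl]-6-methoxy-3-(4-methoxybenzyl)phenyl}(4-methoxyphenyl)methanol (racemic carbinol) | COc1ccc(Cc2ccc(OC)c(C(O)c3ccc(OC)cc3)c2C2(Cc3cc(OC)cc(OC)c3)SCCCS2)cc1 | intermediate
15 | 2-[2-(3,5-dimethoxyphenyl)ethyl]-4-methoxy-1,3-bis(4-methoxybenzyl)benzene | COc1ccc(Cc2ccc(OC)c(Cc3ccc(OC)cc3)c2CCc2cc(OC)cc(OC)c2)cc1 | intermediate
16 | 3-[2-(3-hydroxy-5-methoxyphenyl)ethyl]-2,4-bis(4-hydroxybenzyl)phenol (achiral) | COc1cc(O)cc(CCc2c(Cc3ccc(O)cc3)ccc(O)c2Cc2ccc(O)cc2)c1 | target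

**Totals**
- Total step count: 5.
- Longest linear sequence: 4 (step 1 or 2, then steps 3, 4 and 5).

**Three steps most likely to fail**

Step 3. The tertiary anion 10 must attack the aryne carbon next to the benzyl group, and the crowded aryllithium 13 must live long enough to be trapped. Self-addition of 11 to 12 and stray proton transfer are the main threats.

The fallback builds the central ring instead of substituting it, and it keeps the same masked acyl anion. It sets out from 8 and comes back to the route at 15. Cyclohexane-1,3-dione, 9 and Hantzsch ester (L-proline, CH2Cl2, rt) give 2-(4-methoxybenzyl)cyclohexane-1,3-dione F1. HC(OMe)3, MeOH and catalytic TsOH then give 3-methoxy-2-(4-methoxybenzyl)cyclohex-2-en-1-one F2. LDA (THF, −78 °C) followed by 1 with NaI gives racemic 3-methoxy-2,6-bis(4-methoxybenzyl)cyclohex-2-en-1-one F3. Anion 10 (from 8 and n-BuLi, with CeCl3 to suppress enolisation) adds 1,2 to the vinylogous ester carbonyl. Aqueous HCl then completes the Stork–Danheiser transposition to racemic 3-[2-(3,5-dimethoxybenzyl)-1,3-dithian-2-yl]-2,4-bis(4-methoxybenzyl)cyclohex-2-en-1-one F4. Raney Ni gives 3-[2-(3,5-dimethoxyphenyl)ethyl]-2,4-bis(4-methoxybenzyl)cyclohex-2-en-1-one F5. Finally, I2 in refluxing MeOH aromatises the enone directly to the aryl methyl ether 15.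

Step 4. The hindered benzhydrol may survive Raney nickel while the sulfur is removed, or the desulfurization may stall.

The fallback separates the two reductions by mechanism. It sets out from 14 and comes back at 15. Ionic deoxygenation (Et3SiH, TFA, CH2Cl2, 0 °C) through the p-anisyl-stabilised cation gives 2-(3,5-dimethoxybenzyl)-2-[3-methoxy-2,6-bis(4-methoxybenzyl)phenyl]-1,3-dithiane F6. Only C–S bonds then remain to be cut, with nickel boride (NiCl2·6H2O, NaBH4, MeOH/THF), which gives 15.

Step 5. The trialkyl-substituted central ring may be cleaved incompletely, or the resorcinol ring may lose both methyl groups.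

The fallback strips every methyl and puts one back. It sets out from 15 and comes back at 16. BBr3 (excess, CH2Cl2, −78 °C → rt) gives 5-{2-[3-hydroxy-2,6-bis(4-hydroxybenzyl)phenyl]ethyl}benzene-1,3-diol F7. MeI (1.0 equiv) and K2CO3 (1.0 equiv) in acetone then methylate preferentially one of the two equivalent resorcinol OH groups. These are the most acidic hydroxyls (pKa about 9.4, against about 10.2–10.6 for the alkylphenol OH groups). This gives 16 after chromatography, and unreacted F7 is recycled.

**Further compounds**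
F1 | step 3 | 2-(4-methoxybenzyl)cyclohexane-1,3-dione | O=C1CCCC(=O)C1Cc1ccc(OC)cc1
F2 | step 3 | 3-methoxy-2-(4-methoxybenzyl)cyclohex-2-en-1-one | COC1=C(Cc2ccc(OC)cc2)C(=O)CCC1
F3 | step 3 | (±)-3-methoxy-2,6-bis(4-methoxybenzyl)cyclohex-2-en-1-one | COC1=C(Cc2ccc(OC)cc2)C(=O)C(Cc2ccc(OC)cc2)CC1
F4 | step 3 | (±)-3-[2-(3,5-dimethoxybenzyl)-1,3-dithian-2-yl]-2,4-bis(4-methoxybenzyl)cyclohex-2-en-1-one | O=C1CCC(Cc2ccc(OC)cc2)C(C2(Cc3cc(OC)cc(OC)c3)SCCCS2)=C1Cc1ccc(OC)cc1
F5 | step 3 | (±)-3-[2-(3,5-dimethoxyphenyl)ethyl]-2,4-bis(4-methoxybenzyl)cyclohex-2-en-1-one | O=C1CCC(Cc2ccc(OC)cc2)C(CCc2cc(OC)cc(OC)c2)=C1Cc1ccc(OC)cc1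
F6 | step 4 | 2-(3,5-dimethoxybenzyl)-2-[3-methoxy-2,6-bis(4-methoxybenzyl)phenyl]-1,3-dithiane | COc1ccc(Cc2ccc(OC)c(Cc3ccc(OC)cc3)c2C2(Cc3cc(OC)cc(OC)c3)SCCCS2)cc1
F7 | step 5 | 5-{2-[3-hydroxy-2,6-bis(4-hydroxybenzyl)phenyl]ethyl}benzene-1,3-diol | Oc1ccc(Cc2ccc(O)c(Cc3ccc(O)cc3)c2CCc2cc(O)cc(O)c2)cc1
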